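The numbers in the tables stem from a simulated flask with constants of no real substance; scatter was added.

The target of the north-west flask, the very flask asked about, showed no rise between its last two readings: it read 42% at 15.0 min and 42% at 25.0 min, while side product kept growing.

the same everywhere: solid substrate 0.10 M

| flask | reagent | remark | time |
|---|---|---|---|
| north-west | 0.11 M (fed, over 5.0 min) | the very flask that is asked about, followed so far; the fed solution adds 0.10 times the starting volume |  |
| west | 0.17 M (fed, over 5.0 min) | run made earlier; the fed solution adds 0.10 times the starting volume |  |
| flask | 0.110 M (fed, over 5.0 min) | the fed solution adds 0.10 times the starting volume | 1.0 h |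

| run | time / min | target / % | side product / % |
|---|---|---|---|
| north-west | 3.00 | 6 | 3 |
| north-west | 8.00 | 24 | 3 |
| north-west | 15.0 | 42 | 11 |
| north-west | 25.0 | 42 | 16 |
| west | 10.0 | 44 | 6 |
| west | 20.0 | 53 | 13 |
| west | 30.0 | 52 | 17 |
| west | 40.0 | 50 | 19 |

(readings scatter by 1.5 percentage points)

- in percentages every species weighs as the solid substrate in it: one side product counts as two
- charges are per starting volume, the dose included; the dosed solution carries all of it
- as a solid, counted per litre of solution: solid substrate
- at the start none of the solid substrate is in solution

- concentration of target at 1.0 h, in M
- concentration of side product at 1.0 h, in M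
- concentration of reagent at 1.0 h, in M

1. First rung: the feed ended at 5.0 min, and the north-west target, at 24% by 8.00 min, was still climbing.

2. Next rung: the north-west target read flat from 15.0 min, yet side product in that run gained 5 percentage points afterwards. So I looked at m, the share of the charge that is neither target nor side product.

3. Last rung: one side product counts as two, and I assumed the gain to be second-order in m. In the west run m read 31.0% at 30.0 min. From the readings of that run I kept 0.0312 /min as the leak constant λ, the fraction of charge turned to side product per minute divided by the square of m.

4. Check on the north-west run: with m at 42.0%, λ gives 5.5 points over the stretch in step 2.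

5. The leak's time scale, 1/(λm), is 76.3 min, longer than the 1.0 h asked, so I expected it still running then. Taking m midway between the two runs, I reckoned side product at 30.6%, or 0.0139 M. I reckoned nothing for target or reagent.

The forecast gave 0.034 M target, 0.0105 M side product and 0.002 M reagent, holding that “reagent should be essentially gone by 1 h”.

The flask gave 0.0307 M target, 0.0154 M side product and 0.0363 M reagent.

    2 reagent → self-condensation product (k = 0.00216 /M/s)
    dissolved substrate + reagent ⇌ target (K = 25.0 /M, k = 0.0224 /M/s)
    2 dissolved substrate → side product (k = 0.00330 /M/s)
    solid substrate ⇌ dissolved substrate, rate k4*(cs4 - [dissolved substrate]) while solid is left; crystals form when [dissolved substrate] > cs4 (solubility = 0.0760 M, k = 0.00408 /s)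

My side product fell short of the flask's, which held 34.0%, and m there stood as dissolved substrate, 32.2%. The neighbour charged with 0.44 M of reagent ended with m at 29.8%. Held there for 1.0 h, λ gives 16.6% side product, and that neighbour simulated 14.5%.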